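**Retrosynthetic overview**

1. Target 16 ⇐ hydrogenolysis of benzyl ether 15 ⇐ O-methylation of bis(4-hydroxycoumarin) 14.
2. Key step: 14 ⇐ twofold intermolecular Claisen condensation of the biaryl bis(2-hydroxyacetophenone) 11 with diethyl carbonate 12 (forms C2–C3 and C2'–C3'), each followed by lactonisation.
3. 11 ⇐ selective benzylation of triol 10 ⇐ BCl3 dealkylation of diketone 9 ⇐ twofold Friedel–Crafts acetylation of biaryl 8.
4. 8 ⇐ Suzuki–Miyaura coupling of bromide 3 (from orcinol, as isopropyl ethers) with boronic acid 7 (from 3,5-dimethoxytoluene by directed lithiation).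
5. Ring order: both benzene rings are bought, the biaryl bond is made first, and the two pyranone rings are closed last and together in the Claisen step.

Assumption: the SMILES carries no stereodescriptor and the only stereogenic element is the hindered biaryl axis, so the axis is left uncontrolled and the compound is made as the racemate that the SMILES describes.

Ring B is the ring derived from orcinol; it becomes the 6-linked coumarin carrying the free 7-OH. Ring A is the ring derived from 3,5-dimethoxytoluene; it becomes the 8'-linked coumarin carrying the 7'-OMe.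

**Route**

Step 1
Reactants: 1 orcinol (5-methylbenzene-1,3-diol)
Product: 2 1,3-diisopropoxy-5-methylbenzene
Conditions: 2-bromopropane (3 equiv), K2CO3 (3 equiv), DMF, 70 °C
Reagents that add atoms: 2-bromopropane, CC(C)Br
Why: Williamson ether synthesis alkylates both phenoxides to a symmetric diether whose isopropyl groups can later be removed by BCl3 without loss of unchelated methyl ethers; no stereocentre is formed.

Step 2
Reactants: 2 1,3-diisopropoxy-5-methylbenzene
Product: 3 2-bromo-1,5-diisopropoxy-3-methylbenzene
Conditions: NBS (1.0 equiv), MeCN, 0 °C → rt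
Reagents that add atoms: N-bromosuccinimide, O=C1CCC(=O)N1Br
Why: Electrophilic aromatic bromination occurs once, para to one isopropoxy group and ortho to the methyl, because the site between the two bulky isopropoxy groups is shielded and the two remaining sites are equivalent by symmetry; no stereocentre is formed.

Step 3
Reactants: 4 1,3-dimethoxy-5-methylbenzene (3,5-dimethoxytoluene)
Product: 7 (2,6-dimethoxy-4-methylphenyl)boronic acid, via (2,6-dimethoxy-4-methylphenyl)lithium 5 (not isolated), via dimethyl (2,6-dimethoxy-4-methylphenyl)boronate 6 (not isolated)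
Conditions: n-BuLi (1.1 equiv), THF, 0 °C → rt; B(OMe)3 (1.5 equiv), −78 °C → rt; 1 M HCl, 0 °C
Reagents that add atoms: trimethyl borate, COB(OC)OC; water, O
Why: Directed ortho-metalation removes the most acidic ring proton, the one flanked by both methoxy groups, and the aryllithium is trapped by the borate and hydrolysed to the boronic acid; no stereocentre is formed.

Step 4
Reactants: 3 2-bromo-1,5-diisopropoxy-3-methylbenzene; 7 (2,6-dimethoxy-4-methylphenyl)boronic acid (1.5 equiv)
Product: 8 2,4-diisopropoxy-2',6'-dimethoxy-4',6-dimethyl-1,1'-biphenyl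
Conditions: Pd(OAc)2 (5 mol %), SPhos (10 mol %), K3PO4 (3 equiv), toluene/H2O 10:1, 100 °C
Reagents that add atoms: none
Why: In this Suzuki–Miyaura coupling the bulky electron-rich SPhos ligand on zerovalent palladium permits oxidative addition to the hindered bromide and reductive elimination to the tetra-ortho-substituted biaryl, with excess 7 covering protodeboronation; the new biaryl axis is not yet stereogenic.

Step 5
Reactants: 8 2,4-diisopropoxy-2',6'-dimethoxy-4',6-dimethyl-1,1'-biphenyl
Product: 9 1-[3-(3-acetyl-2,6-dimethoxy-4-methylphenyl)-4,6-diisopropoxy-2-methylphenyl]ethan-1-one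
Conditions: AcCl (2.6 equiv), SnCl4 (2.6 equiv), CH2Cl2, −20 → 0 °C; ice/H2O
Reagents that add atoms: acetyl chloride, CC(Cl)=O
Why: In this twofold Friedel–Crafts acylation each ring reacts at its only accessible activated site, ortho to the methyl and para to an alkoxy group (the two such sites of ring A are enantiotopic, the site between the isopropoxy groups of ring B is blocked), and a ring acylated once is deactivated so the second acetyl enters the other ring; the axis becomes stereogenic without control, as the assumption allows.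

Any material that has already lost the alkyl group ortho to an acetyl converges on 10 in step 6.

Step 6
Reactants: 9 1-[3-(3-acetyl-2,6-dimethoxy-4-methylphenyl)-4,6-diisopropoxy-2-methylphenyl]ethan-1-one
Product: 10 1-[3-(3-acetyl-2-hydroxy-6-methoxy-4-methylphenyl)-4,6-dihydroxy-2-methylphenyl]ethan-1-one
Conditions: BCl3 (6 equiv, 1 M in CH2Cl2), CH2Cl2, −78 → 0 °C; H2O
Reagents that add atoms: none
Why: In this Lewis-acid ether cleavage BCl3 removes both isopropyl ethers and the one methyl ether chelated to an ortho acetyl group, while the unchelated methyl ether of ring A survives at 0 °C, which sets apart the future 7'-OMe from the future 7-OH; the axis is untouched.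

Step 7
Reactants: 10 1-[3-(3-acetyl-2-hydroxy-6-methoxy-4-methylphenyl)-4,6-dihydroxy-2-methylphenyl]ethan-1-one
Product: 11 1-[3-(3-acetyl-2-hydroxy-6-methoxy-4-methylphenyl)-4-(benzyloxy)-6-hydroxy-2-methylphenyl]ethan-1-one
Conditions: BnBr (1.05 equiv), K2CO3 (1.2 equiv), acetone, 56 °C
Reagents that add atoms: benzyl bromide, BrCc1ccccc1
Why: In this selective Williamson alkylation the two phenols ortho to an acetyl group are held in strong intramolecular hydrogen bonds and stay unreactive, so only the free, more acidic phenol of ring B next to the axis is benzylated; no stereocentre is formed.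

Step 8
Reactants: 11 1-[3-(3-acetyl-2-hydroxy-6-methoxy-4-methylphenyl)-4-(benzyloxy)-6-hydroxy-2-methylphenyl]ethan-1-one; 12 diethyl carbonate (20 equiv)
Product: 14 7-(benzyloxy)-4,4'-dihydroxy-7'-methoxy-5,5'-dimethyl-2H,2'H-[6,8'-bichromene]-2,2'-dione, via bis(beta-keto ester) 13 (not isolated)
Conditions: NaH (10 equiv), toluene, 110 °C; H2O, then 2 M HCl to pH 2
Reagents that add atoms: diethyl carbonate, CCOC(=O)OCC
Why: In this twofold crossed Claisen condensation each methyl-ketone enolate is acylated by diethyl carbonate, driven by deprotonation of the beta-keto ester, and the neighbouring phenoxide then closes the lactone with loss of ethoxide to give the 4-hydroxycoumarin; no stereocentre is formed and the axis is untouched.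

Step 9
Reactants: 14 7-(benzyloxy)-4,4'-dihydroxy-7'-methoxy-5,5'-dimethyl-2H,2'H-[6,8'-bichromene]-2,2'-dione
Product: 15 7-(benzyloxy)-4,4',7'-trimethoxy-5,5'-dimethyl-2H,2'H-[6,8'-bichromene]-2,2'-dione
Conditions: Me2SO4 (3 equiv), K2CO3 (4 equiv), acetone, 56 °C
Reagents that add atoms: dimethyl sulfate, COS(=O)(=O)OC
Why: O-alkylation (SN2) of the two vinylogous carboxylic acids with the hard electrophile Me2SO4 gives the 4-methoxycoumarins in preference to C3-methyl or 2-methoxychromone isomers; no stereocentre is formed.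

Step 10
Reactants: 15 7-(benzyloxy)-4,4',7'-trimethoxy-5,5'-dimethyl-2H,2'H-[6,8'-bichromene]-2,2'-dione
Product: 16 7-hydroxy-4,4',7'-trimethoxy-5,5'-dimethyl-2H,2'H-[6,8'-bichromene]-2,2'-dione (target, racemic axis)
Conditions: H2 (1 atm), 10% Pd/C, EtOAc/MeOH 1:1, rt
Reagents that add atoms: none
Why: Catalytic hydrogenolysis cleaves the benzylic C–O bond under conditions that leave the aryl methyl ethers and the electron-rich trisubstituted 4-methoxycoumarin double bonds untouched; the axis is unaffected.

**Compound list**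

1 | orcinol (5-methylbenzene-1,3-diol) | Cc1cc(O)cc(O)c1 | starting material
2 | 1,3-diisopropoxy-5-methylbenzene | Cc1cc(OC(C)C)cc(OC(C)C)c1 | intermediate
3 | 2-bromo-1,5-diisopropoxy-3-methylbenzene | Cc1cc(OC(C)C)cc(OC(C)C)c1Br | intermediate
4 | 1,3-dimethoxy-5-methylbenzene (3,5-dimethoxytoluene) | COc1cc(C)cc(OC)c1 | starting material
5 | (2,6-dimethoxy-4-methylphenyl)lithium | COc1cc(C)cc(OC)c1[Li] | intermediate (not isolated)
6 | dimethyl (2,6-dimethoxy-4-methylphenyl)boronate | COB(OC)c1c(OC)cc(C)cc1OC | intermediate (not isolated)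
7 | (2,6-dimethoxy-4-methylphenyl)boronic acid | COc1cc(C)cc(OC)c1B(O)O | intermediate
8 | 2,4-diisopropoxy-2',6'-dimethoxy-4',6-dimethyl-1,1'-biphenyl | COc1cc(C)cc(OC)c1-c1c(C)cc(OC(C)C)cc1OC(C)C | intermediate
9 | 1-[3-(3-acetyl-2,6-dimethoxy-4-methylphenyl)-4,6-diisopropoxy-2-methylphenyl]ethan-1-one | COc1cc(C)c(C(C)=O)c(OC)c1-c1c(C)c(C(C)=O)c(OC(C)C)cc1OC(C)C | intermediate
10 | 1-[3-(3-acetyl-2-hydroxy-6-methoxy-4-methylphenyl)-4,6-dihydroxy-2-methylphenyl]ethan-1-one | COc1cc(C)c(C(C)=O)c(O)c1-c1c(C)c(C(C)=O)c(O)cc1O | intermediate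
11 | 1-[3-(3-acetyl-2-hydroxy-6-methoxy-4-methylphenyl)-4-(benzyloxy)-6-hydroxy-2-methylphenyl]ethan-1-one | COc1cc(C)c(C(C)=O)c(O)c1-c1c(C)c(C(C)=O)c(O)cc1OCc1ccccc1 | intermediate
12 | diethyl carbonate | CCOC(=O)OCC | starting material
13 | ethyl 3-[3-[6-(benzyloxy)-3-(3-ethoxy-3-oxopropanoyl)-4-hydroxy-2-methylphenyl]-2-hydroxy-4-methoxy-6-methylphenyl]-3-oxopropanoate (bis(beta-keto ester)) | COc1cc(C)c(C(=O)CC(=O)OCC)c(O)c1-c1c(C)c(C(=O)CC(=O)OCC)c(O)cc1OCc1ccccc1 | intermediate (not isolated)
14 | 7-(benzyloxy)-4,4'-dihydroxy-7'-methoxy-5,5'-dimethyl-2H,2'H-[6,8'-bichromene]-2,2'-dione | COc1cc(C)c2c(O)cc(=O)oc2c1-c1c(OCc3ccccc3)cc2oc(=O)cc(O)c2c1C | intermediate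
15 | 7-(benzyloxy)-4,4',7'-trimethoxy-5,5'-dimethyl-2H,2'H-[6,8'-bichromene]-2,2'-dione | COc1cc(C)c2c(OC)cc(=O)oc2c1-c1c(OCc3ccccc3)cc2oc(=O)cc(OC)c2c1C | intermediate
16 | 7-hydroxy-4,4',7'-trimethoxy-5,5'-dimethyl-2H,2'H-[6,8'-bichromene]-2,2'-dione (racemic axis) | COc1cc(C)c2c(OC)cc(=O)oc2c1-c1c(O)cc2oc(=O)cc(OC)c2c1C | target

**Totals and risks**

Total step count: 10. Longest linear sequence: 9 steps (orcinol 1 → 16 through steps 1, 2 and 4–10); step 3 is a one-step side branch.

Three steps most likely to fail:

Step 4 (tetra-ortho-substituted Suzuki coupling; protodeboronation of 7 or a stalled coupling). Fallback: a Negishi coupling. It sets out from aryllithium 5 (made from 4 as in step 3) and bromide 3. Compound 5 is transmetalated with ZnCl2 in THF (0 °C → rt) to (2,6-dimethoxy-4-methylphenyl)zinc chloride F1. F1 is coupled with 3 using Pd2(dba)3/RuPhos in THF/NMP at 70 °C. The product is 8, where the route is rejoined.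

Step 5 (twofold Friedel–Crafts acetylation; incomplete second acylation or premature loss of isopropyl groups). Fallback: bromination, organolithium addition and oxidation. It sets out from 8. NBS (2.1 equiv, MeCN, 0 °C → rt) brominates the same two positions to give 3,3'-dibromo-4,6-diisopropoxy-2',6'-dimethoxy-2,4'-dimethyl-1,1'-biphenyl F2. Double bromine–lithium exchange (n-BuLi, THF, −78 °C) and addition to acetaldehyde gives the bis(1-hydroxyethyl) compound F3 as a diastereomer mixture, which is of no consequence. Dess–Martin periodinane in CH2Cl2 oxidises it to 9, where the route is rejoined.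

Step 8 (twofold Claisen condensation and lactonisation; reaction incomplete at one ring). Fallback: carbonate formation followed by intramolecular acyl transfer. It sets out from 11. Both chelated phenols are acylated with ethyl chloroformate (Et3N, DMAP, CH2Cl2) to the bis(ethyl carbonate) F4. LiN(SiMe3)2 in THF (−78 → 0 °C) forms the ketone enolates, which attack the neighbouring carbonate carbonyl (Baker–Venkataraman-type O→C transfer) and expel ethoxide to close both lactones. Acidification gives 14, where the route is rejoined.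

**Further compounds**

F1 | step 4 | (2,6-dimethoxy-4-methylphenyl)zinc chloride | COc1cc(C)cc(OC)c1[Zn]Cl
F2 | step 5 | 3,3'-dibromo-4,6-diisopropoxy-2',6'-dimethoxy-2,4'-dimethyl-1,1'-biphenyl | COc1cc(C)c(Br)c(OC)c1-c1c(C)c(Br)c(OC(C)C)cc1OC(C)C
F3 | step 5 | 1-[3-[3-(1-hydroxyethyl)-2,6-dimethoxy-4-methylphenyl]-4,6-diisopropoxy-2-methylphenyl]ethan-1-ol (diastereomer mixture) | COc1cc(C)c(C(C)O)c(OC)c1-c1c(C)c(C(C)O)c(OC(C)C)cc1OC(C)C
F4 | step 8 | bis(ethyl carbonate) of 11: 3-acetyl-2-[6-acetyl-3-(benzyloxy)-5-(ethoxycarbonyloxy)-2-... drawn as 11 with both phenolic OH groups converted to OC(=O)OEt | COc1cc(C)c(C(C)=O)c(OC(=O)OCC)c1-c1c(C)c(C(C)=O)c(OC(=O)OCC)cc1OCc1ccccc1
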